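**Assumptions.** The target, C21H22O5, has no stereocentre and is achiral, so "single enantiomer" does not apply. The only stereo-element is the E-enone, which is set in Step 4. Alkylating agents that leave atoms in the product are numbered as compounds.

## Retrosynthetic overview
1. Target 11 comes from 10 by removing one MOM group at O-3.
2. The 1,1-dimethylallyl group at C5 comes from an aromatic Claisen rearrangement of the 4-O-prenyl chalcone 9. C3 carries oxygen, so only C5 can rearomatise.
3. The E-enone comes from a Claisen–Schmidt condensation of aldehyde 7 with 4′-hydroxyacetophenone 8.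
4. Aldehyde 7 comes from 2,3,4-trihydroxybenzaldehyde 1 by three O-alkylations in order of OH reactivity: 4-OH (most acidic), then 3-OH, then the chelated 2-OH.
5. No rings are formed, because both benzene rings are purchased.

## Route

**Step 1**
Reactants: 1, 2,3,4-trihydroxybenzaldehyde; 2, prenyl bromide
Product: 3, 2,3-dihydroxy-4-(3-methylbut-2-enyloxy)benzaldehyde
Conditions: 2 (1.05 equiv), KHCO3 (1.2 equiv), DMF, rt→40 °C, Ar
Reagents that add atoms: prenyl bromide, CC(C)=CCBr
Why: In this acidity-controlled Williamson etherification, the weak base ionises only the 4-OH (para to CHO, most acidic), while the 2-OH is hydrogen-bonded to CHO and the 3-OH is unconjugated.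

**Step 2**
Reactants: 3; 4, chloromethyl methyl ether (MOMCl)
Product: 5, 2-hydroxy-3-(methoxymethoxy)-4-(prenyloxy)benzaldehyde
Conditions: MOMCl (1.1 equiv), i-Pr2NEt (1.5 equiv), CH2Cl2, 0 °C→rt
Reagents that add atoms: MOMCl, COCCl
Why: In this chelation-controlled O-alkylation (MOM protection), the 2-OH hydrogen-bonded to the aldehyde is inert and only the free 3-OH reacts, which is the same selectivity that gives 2-hydroxy-3,4-bis(MOM) ethers from 1.

**Step 3**
Reactants: 5; 6, iodomethane
Product: 7, 2-methoxy-3-(methoxymethoxy)-4-(prenyloxy)benzaldehyde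
Conditions: MeI (3 equiv), K2CO3 (2 equiv), DMF, rt→40 °C
Reagents that add atoms: iodomethane, CI
Why: This Williamson O-methylation acts on the only remaining OH, excess carbonate in DMF overcomes the chelation, and the MOM group, prenyl ether and CHO are all stable to these conditions.

**Step 4**
Reactants: 7; 8, 4′-hydroxyacetophenone (1.1 equiv)
Product: 9, (E)-1-(4-hydroxyphenyl)-3-[2-methoxy-3-(methoxymethoxy)-4-(prenyloxy)phenyl]prop-2-en-1-one
Conditions: 50% aq KOH (about 10 equiv), EtOH, 0 °C→rt, 24–36 h, N2; then cold 1 M HCl to pH 5–6
Reagents that add atoms: coupling partner 8 only, CC(=O)c1ccc(O)cc1 (water is lost)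
Why: This Claisen–Schmidt (crossed aldol, E1cB) condensation uses a non-enolisable aldehyde with no free OH, so it stays electrophilic, and reversible dehydration gives the thermodynamic E-enone (J about 15.5 Hz).

**Step 5**
Reactants: 9
Product: 10, (E)-3-[4-hydroxy-2-methoxy-3-(methoxymethoxy)-5-(2-methylbut-3-en-2-yl)phenyl]-1-(4-hydroxyphenyl)prop-2-en-1-one
Conditions: degassed EtOH–H2O (4:1), sealed tube, 130 °C, 16–24 h
Reagents that add atoms: none
Why: In this water-accelerated aromatic Claisen [3,3]-sigmatropic rearrangement, allyl inversion turns O-prenyl into C-(1,1-dimethylallyl), only C5–H allows rearomatisation because migrations to C3 or C1 are reversible dead ends, and the E-enone is untouched.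

**Step 6**
Reactants: 10
Product: 11, target, (E)-3-[3,4-dihydroxy-2-methoxy-5-(2-methylbut-3-en-2-yl)phenyl]-1-(4-hydroxyphenyl)prop-2-en-1-one
Conditions: 2 M aq HCl–MeOH (1:5), 45 °C, about 2 h, N2
Reagents that add atoms: none
Why: This acid hydrolysis of the MOM acetal spares the monosubstituted vinyl group, which is too weakly basic to protonate and cyclise under mild acid, and flavanone closure is impossible without a 2′-OH.

## Compound list
1 | 2,3,4-trihydroxybenzaldehyde | O=Cc1ccc(O)c(O)c1O | starting material
2 | prenyl bromide (1-bromo-3-methylbut-2-ene) | CC(C)=CCBr | starting material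
3 | 2,3-dihydroxy-4-(prenyloxy)benzaldehyde | O=Cc1ccc(OCC=C(C)C)c(O)c1O | intermediate
4 | chloromethyl methyl ether | COCCl | starting material
5 | 2-hydroxy-3-(methoxymethoxy)-4-(prenyloxy)benzaldehyde | O=Cc1ccc(OCC=C(C)C)c(OCOC)c1O | intermediate
6 | iodomethane | CI | starting material
7 | 2-methoxy-3-(methoxymethoxy)-4-(prenyloxy)benzaldehyde | O=Cc1ccc(OCC=C(C)C)c(OCOC)c1OC | intermediate
8 | 4′-hydroxyacetophenone | CC(=O)c1ccc(O)cc1 | starting material
9 | (E)-4-O-prenyl-3-O-MOM chalcone | COCOc1c(OCC=C(C)C)ccc(/C=C/C(=O)c2ccc(O)cc2)c1OC | intermediate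
10 | (E)-5-(1,1-dimethylallyl)-3-O-MOM chalcone | C=CC(C)(C)c1cc(/C=C/C(=O)c2ccc(O)cc2)c(OC)c(OCOC)c1O | intermediate
11 | 5-(1,1-dimethylallyl)-3,4,4′-trihydroxy-2-methoxychalcone (IN0234) | C=CC(C)(C)c1cc(/C=C/C(=O)c2ccc(O)cc2)c(OC)c(O)c1O | target

## Step count
Total steps: 6. Longest linear sequence: 6, running 1→3→5→7→9→10→11, with 8 purchased. Steps 2 and 3 can be run in one pot (5 operations) once the O-3 selectivity has been confirmed by the chelated OH signal of 5 at δ about 11.

## Three steps most likely to fail

1. **Step 5 (Claisen rearrangement).**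
   - Risk: the ether sits para to an electron-withdrawing enone, so deprenylation or cyclisation may compete.
   - Fallback: abandon the sigmatropic route.
     - Brominate 3,4-dihydroxy-2-methoxybenzaldehyde at C5.
     - Protect both hydroxyls as MOM ethers.
     - Install the reverse-prenyl group by a γ-selective Pd-catalysed Suzuki–Miyaura coupling with prenyl-Bpin.
     - Finish with the Claisen–Schmidt condensation and global MOM removal.

2. **Step 1 (mono-4-O-prenylation).**
   - Risk: the triol is prone to oxidation, and over-alkylation or C-alkylation may occur.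
   - Fallback: change the order of events.
     - Convert 1 to its 3,4-bis-MOM ether, methylate at O-2, and remove the MOM groups to give 3,4-dihydroxy-2-methoxybenzaldehyde.
     - Prenylate O-4, where only two hydroxyls of very different acidity compete.
     - Carry out the aldol condensation, then run the Claisen rearrangement as a neutral, protecting-group-free last step.

3. **Step 2 (O-3 versus O-2 selectivity).**
   - Risk: a mixture of regioisomers.
   - Fallback: over-protect and then differentiate.
     - Make the 2,3-bis-MOM ether of 3.
     - Cleave only the MOM group ortho to the carbonyl by chelation-assisted deprotection (MgBr2·OEt2 or I2/MeOH) to give 5.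
     - Continue from Step 3.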